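Assumption: ovatodiolide numbering is used (C1 ring-fusion CH, C14 lactone O–CH, C10 butenolide O–CH, C5 the CH–OOH carbon); the SMILES is read as 1R,5R,10R,14S with a trans-fused α-methylene lactone.

**Retrosynthetic overview**
1. Target ⇐ ovatodiolide: a last-step singlet-oxygen ene reaction puts OOH on C5 and moves the C4=C5 olefin to C4=CH2.
2. Ovatodiolide ⇐ open-chain butenolide carrying an enal (C14) and a (Z)-2-(methoxycarbonyl)allylboronate (C1): one intramolecular allylboration–lactonization forms the 14-membered carbocycle and the trans α-methylene lactone together and sets C1 and C14.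
3. That precursor ⇐ RCM (butenolide) of the ester between a 2-substituted acrylic acid and an (R)-propenyl carbinol (C10 from asymmetric propargylation).
4. Acid ⇐ Negishi coupling (C5–C6) of an (E)-vinyl iodide/allylboronate with the zinc reagent from α-methylene-γ-butyrolactone; both E-trisubstituted olefins come from Zr-catalysed alkyne carboalumination.
5. Ring order: butenolide first, then carbocycle and α-methylene lactone in one operation.

**Route**

Step 1
Reactants: 1 pent-4-yn-1-ol
Product: 3 (E)-5-iodo-4-methylpent-4-en-1-ol, via alkenylalane 2 (not isolated)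
Conditions: Me3Al (3 equiv), Cp2ZrCl2 (25 mol %), CH2Cl2, 0 °C to rt; then I2, THF, −30 °C
Reagents that add atoms: trimethylaluminium C[Al](C)C; iodine II
Why: Negishi Zr-catalysed carboalumination adds Me and Al syn across the alkyne and iodinolysis proceeds with retention, giving the E-trisubstituted vinyl iodide.

Step 2
Reactants: 3 (E)-5-iodo-4-methylpent-4-en-1-ol
Product: 4 (E)-5-iodo-4-methylpent-4-enal
Conditions: Dess–Martin periodinane, CH2Cl2, rt
Reagents that add atoms: none
Why: Dess–Martin oxidation of a primary alcohol leaves the vinyl iodide untouched.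

Step 3
Reactants: 4 (E)-5-iodo-4-methylpent-4-enal
Product: 5 (E)-1-iodo-2-methylhex-1-en-5-yne
Conditions: dimethyl (1-diazo-2-oxopropyl)phosphonate, K2CO3, MeOH, 0 °C to rt
Reagents that add atoms: dimethyl (1-diazo-2-oxopropyl)phosphonate CC(=O)C(=[N+]=[N-])P(=O)(OC)OC
Why: Seyferth–Gilbert homologation (Ohira–Bestmann variant) turns the aldehyde into the terminal alkyne under mild base.

Step 4
Reactants: 5 (E)-1-iodo-2-methylhex-1-en-5-yne
Product: 7 methyl (E)-7-iodo-6-methylhept-6-en-2-ynoate, via lithium acetylide 6 (not isolated)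
Conditions: LiN(SiMe3)2, THF, −78 °C; then ClCO2Me, −78 to 0 °C
Reagents that add atoms: methyl chloroformate COC(=O)Cl
Why: C-acylation of a lithium acetylide; the amide base does not exchange the vinyl iodide.

Step 5
Reactants: 7 methyl (E)-7-iodo-6-methylhept-6-en-2-ynoate
Product: 9 methyl (2Z,6E)-7-iodo-6-methyl-2-[(4,4,5,5-tetramethyl-1,3,2-dioxaborolan-2-yl)methyl]hepta-2,6-dienoate, via vinylalane 8 (not isolated)
Conditions: i-Bu2AlH, HMPA, THF, 0 °C; then ICH2Bpin, 0 °C to rt
Reagents that add atoms: 2-(iodomethyl)-4,4,5,5-tetramethyl-1,3,2-dioxaborolane ICB1OC(C)(C)C(C)(C)O1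
Why: conjugate syn-hydroalumination of the ynoate followed by C-alkylation with the iodomethylboronate gives the allylboronate with the chain cis to CO2Me (trans to CH2B), the geometry that leads to anti allylboration.

Step 6
Reactants: 10 3-methylideneoxolan-2-one (α-methylene-γ-butyrolactone)
Product: 11 trimethylsilyl 4-iodo-2-methylidenebutanoate
Conditions: Me3SiI, CH2Cl2, 0 °C to rt, dark; concentrated and used crude
Reagents that add atoms: iodotrimethylsilane C[Si](C)(C)I
Why: silyl iodide cleavage of a lactone (O-silylation then SN2 by iodide at the CH2–O carbon) gives the ω-iodo silyl ester; conjugate iodide addition is reversible.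

Step 7
Reactants: 11 trimethylsilyl 4-iodo-2-methylidenebutanoate; 9 methyl (2Z,6E)-7-iodo-6-methyl-2-[(4,4,5,5-tetramethyl-1,3,2-dioxaborolan-2-yl)methyl]hepta-2,6-dienoate
Product: 14 (5E,9Z)-10-(methoxycarbonyl)-6-methyl-2-methylidene-11-(4,4,5,5-tetramethyl-1,3,2-dioxaborolan-2-yl)undeca-5,9-dienoic acid, via alkylzinc iodide 12 (not isolated), via silyl ester 13 (not isolated)
Conditions: Zn dust (TMSCl/BrCH2CH2Br-activated), LiCl, THF, 40 °C; then 9, PdCl2(dppf) (5 mol %), THF, 45 °C; aq. citric acid work-up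
Reagents that add atoms: none
Why: zinc insertion into the primary iodide and Negishi alkyl–alkenyl cross-coupling join C5–C6 with retention of the E olefin; the allyl-Bpin and esters tolerate RZnI, and the silyl ester hydrolyses on work-up.

Step 8
Reactants: 15 (E)-but-2-enal; 16 4,4,5,5-tetramethyl-2-(propa-1,2-dien-1-yl)-1,3,2-dioxaborolane (allenyl-Bpin)
Product: 18 (4R,5E)-hept-5-en-1-yn-4-ol, via O-boryl ether 17 (not isolated)
Conditions: (R)-TRIP (5 mol %), 4 Å MS, toluene, −20 °C; aqueous work-up
Reagents that add atoms: none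
Why: chiral-phosphoric-acid-catalysed propargylation with an allenylboronate through a closed six-membered transition state; (R)-TRIP directs Re-face attack on the enal and sets the 4R carbinol (the future C10).

Step 9
Reactants: 18 (4R,5E)-hept-5-en-1-yn-4-ol
Product: 21 (2E,5R,6E)-3-methylocta-2,6-diene-1,5-diol, via alkenylalane 19 (not isolated), via lithium alanate 20 (not isolated)
Conditions: Me3Al (3 equiv), Cp2ZrCl2 (50 mol %), ClCH2CH2Cl, 0 °C to rt; excess Me3Al removed; n-BuLi, THF, −78 °C; (CH2O)n, −78 °C to rt; aq. Rochelle salt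
Reagents that add atoms: trimethylaluminium C[Al](C)C; formaldehyde (from paraformaldehyde) C=O
Why: Negishi carboalumination of the alkyne (the olefin is inert) and hydroxymethylation of the derived alanate with retention give the E-trisubstituted allylic alcohol; the carbinol centre is untouched.

Step 10
Reactants: 21 (2E,5R,6E)-3-methylocta-2,6-diene-1,5-diol
Product: 22 (2E,5R,6E)-5-hydroxy-3-methylocta-2,6-dienal
Conditions: TEMPO (10 mol %), PhI(OAc)2, CH2Cl2, rt
Reagents that add atoms: none
Why: oxoammonium (TEMPO) oxidation is selective for the primary allylic alcohol over the secondary one.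

Step 11
Reactants: 14 (5E,9Z)-10-(methoxycarbonyl)-6-methyl-2-methylidene-11-(4,4,5,5-tetramethyl-1,3,2-dioxaborolan-2-yl)undeca-5,9-dienoic acid; 22 (2E,5R,6E)-5-hydroxy-3-methylocta-2,6-dienal
Product: 23 (2E,5R,6E)-3-methyl-1-oxoocta-2,6-dien-5-yl ester of acid 14
Conditions: DCC, DMAP (10 mol %), CH2Cl2, 0 °C to rt
Reagents that add atoms: none
Why: Steglich esterification acylates the carbinol oxygen with retention at C5 of 22; the ester-substituted allylboronate does not add to the enal at rt without a catalyst.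

Step 12
Reactants: 23 (2E,5R,6E)-3-methyl-1-oxoocta-2,6-dien-5-yl ester of acid 14
Product: 24 methyl (2Z,6E)-6-methyl-9-{(5R)-5-[(2E)-2-methyl-4-oxobut-2-en-1-yl]-2-oxo-2,5-dihydrofuran-3-yl}-2-[(4,4,5,5-tetramethyl-1,3,2-dioxaborolan-2-yl)methyl]nona-2,6-dienoate
Conditions: second-generation Grubbs catalyst (10 mol %), 1,4-benzoquinone (20 mol %), toluene (5 mM), 80 °C
Reagents that add atoms: none
Why: ring-closing metathesis between the propenyl group and the 1,1-disubstituted acrylate closes the butenolide with loss of propene; the trisubstituted olefins and the enal are spectators.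

Step 13
Reactants: 24 methyl (2Z,6E)-6-methyl-9-{(5R)-5-[(2E)-2-methyl-4-oxobut-2-en-1-yl]-2-oxo-2,5-dihydrofuran-3-yl}-2-[(4,4,5,5-tetramethyl-1,3,2-dioxaborolan-2-yl)methyl]nona-2,6-dienoate
Product: 26 ovatodiolide (1R,10R,14S), via macrocyclic borate 25 (not isolated)
Conditions: (R)-TRIP (30 mol %), 4 Å MS, toluene, 50 °C, syringe-pump addition of 24 (final 2 mM); then TsOH·H2O (20 mol %), rt
Reagents that add atoms: none
Why: Proposed new method: intramolecular, phosphoric-acid-catalysed allylboration of the enal by the 2-(methoxycarbonyl)allylboronate through the closed six-membered chair transition state of the bimolecular reaction (closest known type: acid-catalysed 2-alkoxycarbonyl-allylboration/lactonization of aldehydes), in which the chain trans to CH2B sits equatorial and gives the anti adduct and hence the trans lactone, while (R)-TRIP directs Re-face attack to set C14 as S and thereby C1 as R; the borate then lactonizes with loss of MeOBpin, so the 14-membered carbocycle and the α-methylene lactone form in the same operation.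

Step 14
Reactants: 26 ovatodiolide (1R,10R,14S)
Product: 27 4-methylene-5β-hydroperoxyovatodiolide (1R,5R,10R,14S)
Conditions: O2, tetraphenylporphyrin (1 mol %), visible light, CH2Cl2, −20 °C, to about 70 % conversion
Reagents that add atoms: dioxygen O=O
Why: Schenck ene reaction: singlet oxygen attacks only the electron-rich C4=C5 olefin (C12=C13 is deactivated by the allylic lactone oxygen), takes H from the C4 methyl group and delivers oxygen to C5 from the exposed outer face of the macrocycle, which is expected to give the 5R hydroperoxide found in nature.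

**Compound list**
1 | pent-4-yn-1-ol | C#CCCCO | starting material
2 | dimethyl[(E)-5-(dimethylalumanyloxy)-2-methylpent-1-en-1-yl]alane | C[Al](C)/C=C(\C)CCCO[Al](C)C | intermediate
3 | (E)-5-iodo-4-methylpent-4-en-1-ol | I/C=C(\C)CCCO | intermediate
4 | (E)-5-iodo-4-methylpent-4-enal | I/C=C(\C)CCC=O | intermediate
5 | (E)-1-iodo-2-methylhex-1-en-5-yne | I/C=C(\C)CCC#C | intermediate
6 | lithium acetylide of 5 | [Li]C#CCC/C(C)=C/I | intermediate
7 | methyl (E)-7-iodo-6-methylhept-6-en-2-ynoate | COC(=O)C#CCC/C(C)=C/I | intermediate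
8 | methyl (2E,6E)-2-(diisobutylalumanyl)-7-iodo-6-methylhepta-2,6-dienoate | COC(=O)/C(=C\CC/C(C)=C/I)[Al](CC(C)C)CC(C)C | intermediate
9 | methyl (2Z,6E)-7-iodo-6-methyl-2-[(4,4,5,5-tetramethyl-1,3,2-dioxaborolan-2-yl)methyl]hepta-2,6-dienoate | COC(=O)/C(CB1OC(C)(C)C(C)(C)O1)=C\CC/C(C)=C/I | intermediate
10 | 3-methylideneoxolan-2-one | C=C1CCOC1=O | starting material
11 | trimethylsilyl 4-iodo-2-methylidenebutanoate | C=C(CCI)C(=O)O[Si](C)(C)C | intermediate
12 | {3-[(trimethylsilyloxy)carbonyl]but-3-en-1-yl}zinc iodide | C=C(CC[Zn]I)C(=O)O[Si](C)(C)C | intermediate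
13 | trimethylsilyl ester of 14 | COC(=O)/C(CB1OC(C)(C)C(C)(C)O1)=C\CC/C(C)=C/CCC(=C)C(=O)O[Si](C)(C)C | intermediate
14 | (5E,9Z)-10-(methoxycarbonyl)-6-methyl-2-methylidene-11-(4,4,5,5-tetramethyl-1,3,2-dioxaborolan-2-yl)undeca-5,9-dienoic acid | COC(=O)/C(CB1OC(C)(C)C(C)(C)O1)=C\CC/C(C)=C/CCC(=C)C(=O)O | intermediate
15 | (E)-but-2-enal | C/C=C/C=O | starting material
16 | 4,4,5,5-tetramethyl-2-(propa-1,2-dien-1-yl)-1,3,2-dioxaborolane | C=C=CB1OC(C)(C)C(C)(C)O1 | starting material
17 | O-(pinacolboryl) ether of 18 | C#CC[C@@H](OB1OC(C)(C)C(C)(C)O1)/C=C/C | intermediate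
18 | (4R,5E)-hept-5-en-1-yn-4-ol | C#CC[C@@H](O)/C=C/C | intermediate
19 | alkenylalane from 18 (Me2Al on the terminal vinyl carbon, O–AlMe2) | C[Al](C)/C=C(\C)C[C@@H](O[Al](C)C)/C=C/C | intermediate
20 | lithium butyl alanate of 19 | [Li+].CCCC[Al-](C)(C)/C=C(\C)C[C@@H](O[Al](C)C)/C=C/C | intermediate
21 | (2E,5R,6E)-3-methylocta-2,6-diene-1,5-diol | OC/C=C(\C)C[C@@H](O)/C=C/C | intermediate
22 | (2E,5R,6E)-5-hydroxy-3-methylocta-2,6-dienal | O=C/C=C(\C)C[C@@H](O)/C=C/C | intermediate
23 | (2E,5R,6E)-3-methyl-1-oxoocta-2,6-dien-5-yl ester of acid 14 | COC(=O)/C(CB1OC(C)(C)C(C)(C)O1)=C\CC/C(C)=C/CCC(=C)C(=O)O[C@H](C/C(C)=C/C=O)/C=C/C | intermediate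
24 | methyl (2Z,6E)-6-methyl-9-{(5R)-5-[(2E)-2-methyl-4-oxobut-2-en-1-yl]-2-oxo-2,5-dihydrofuran-3-yl}-2-[(4,4,5,5-tetramethyl-1,3,2-dioxaborolan-2-yl)methyl]nona-2,6-dienoate | COC(=O)/C(CB1OC(C)(C)C(C)(C)O1)=C\CC/C(C)=C/CCC2=C[C@@H](C/C(C)=C/C=O)OC2=O | intermediate
25 | macrocyclic borate (1R,10R,14S): 14-membered carbocycle with C14–O–Bpin and the C1 2-(methoxycarbonyl)vinyl group not yet lactonized | C=C(C(=O)OC)[C@H]1CC/C(C)=C/CCC2=C[C@@H](C/C(C)=C/[C@@H]1OB3OC(C)(C)C(C)(C)O3)OC2=O | intermediate
26 | ovatodiolide (1R,10R,14S) | C=C1C(=O)O[C@H]2/C=C(\C)C[C@@H]3C=C(CC/C=C(\C)CC[C@H]12)C(=O)O3 | intermediate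
27 | 4-methylene-5β-hydroperoxyovatodiolide (1R,5R,10R,14S) | C=C1C(=O)O[C@H]2/C=C(\C)C[C@@H]3C=C(CC[C@@H](OO)C(=C)CC[C@H]12)C(=O)O3 | target

**Count**
Total steps: 14. Longest linear sequence: 10 (steps 1–5, 7, 11–14).

**Steps most likely to fail, with fallbacks**

Step 13 (macrocyclizing allylboration: ring closure at high dilution and the facial selectivity are both unproven). The fallback sets out from 14 and 22 and returns at 26. (R)-TRIP-catalysed bimolecular allylboration of the enal of 22 with boronate 14, then acid-promoted lactonization, gives the trans-lactone seco hydroxy acid F1. Yamaguchi macrolactonization (2,4,6-trichlorobenzoyl chloride, Et3N, DMAP, toluene, high dilution) closes the 15-membered diolide F2. Transannular ring-closing metathesis (second-generation Hoveyda–Grubbs catalyst, toluene, 80 °C) then contracts it to the butenolide and carbocycle of 26. The large ring is thus closed by C–O bond formation, and C1/C14 are set in a bimolecular catalyst-controlled step.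

Step 14 (ene reaction: the competing tertiary 4-hydroperoxide and the C5 face selectivity rest on substrate control). The fallback sets out from 26 and returns at 27. mCPBA epoxidizes the C4=C5 olefin from the exposed face to give the (4S,5S)-4,5-epoxide F3. TMSOTf/2,6-lutidine isomerizes it to the exo-methylene allylic silyl ether F4, and mild aqueous acid gives the (5S)-allylic alcohol F5. MsCl/Et3N at −40 °C gives the mesylate F6, and SN2 displacement with anhydrous ethereal H2O2 inverts C5 to give 27. The regiochemistry is then reagent-defined, and the inversion covers the case in which the exposed face gives the wrong C5 epimer in the ene reaction.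

Step 7 (together with step 6: the acrylate-bearing zinc reagent and its precursor are the least precedented building blocks). The fallback sets out from 9 and returns at 14. Negishi coupling of 9 with [4-(trimethylsilyl)but-3-yn-1-yl]zinc bromide (PdCl2(dppf), THF) gives the silyl enyne F7. K2CO3/MeOH gives the terminal alkyne F8. Pd-catalysed Markovnikov hydrocarboxylation with formic acid (Pd(OAc)2, Xantphos, HCO2H, Ac2O cat., toluene, 80 °C) then builds the 2-substituted acrylic acid 14.

**Further compounds**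
F1 | step 13 | seco hydroxy acid (trans α-methylene lactone with free C10–OH and acrylic acid) | C=C1C(=O)O[C@@H](/C=C(\C)C[C@@H](O)/C=C/C)[C@@H]1CC/C(C)=C/CCC(=C)C(=O)O
F2 | step 13 | 15-membered diolide (acrylate ester of the C10 carbinol) | C=C1C(=O)O[C@H]2/C=C(\C)C[C@H](/C=C/C)OC(=O)C(=C)CC/C=C(\C)CC[C@H]12
F3 | step 14 | (4S,5S)-4,5-epoxyovatodiolide | C=C1C(=O)O[C@H]2/C=C(\C)C[C@@H]3C=C(CC[C@@H]4O[C@@]4(C)CC[C@H]12)C(=O)O3
F4 | step 14 | (5S)-4-methylene-5-(trimethylsilyloxy)ovatodiolide | C=C1C(=O)O[C@H]2/C=C(\C)C[C@@H]3C=C(CC[C@H](O[Si](C)(C)C)C(=C)CC[C@H]12)C(=O)O3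
F5 | step 14 | (5S)-4-methylene-5-hydroxyovatodiolide | C=C1C(=O)O[C@H]2/C=C(\C)C[C@@H]3C=C(CC[C@H](O)C(=C)CC[C@H]12)C(=O)O3
F6 | step 14 | (5S)-4-methylene-5-(methanesulfonyloxy)ovatodiolide | C=C1C(=O)O[C@H]2/C=C(\C)C[C@@H]3C=C(CC[C@H](OS(C)(=O)=O)C(=C)CC[C@H]12)C(=O)O3
F7 | step 7 | methyl (2Z,6E)-6-methyl-2-[(4,4,5,5-tetramethyl-1,3,2-dioxaborolan-2-yl)methyl]-11-(trimethylsilyl)undeca-2,6-dien-10-ynoate | COC(=O)/C(CB1OC(C)(C)C(C)(C)O1)=C\CC/C(C)=C/CCC#C[Si](C)(C)C
F8 | step 7 | methyl (2Z,6E)-6-methyl-2-[(4,4,5,5-tetramethyl-1,3,2-dioxaborolan-2-yl)methyl]undeca-2,6-dien-10-ynoate | COC(=O)/C(CB1OC(C)(C)C(C)(C)O1)=C\CC/C(C)=C/CCC#C
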